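**Retrosynthetic overview**
- The 6-hydroxy-2H-chromene (the only ring, formed last) comes from a para-(Z)-γ-hydroxyalkenyl phenol by oxidative spirocyclisation and a ring-expanding cationic 1,2-alkenyl shift (dienone–phenol type).
- The aryl–alkene bond comes from Sonogashira coupling of 4-iodo-3-methylphenol (from m-cresol) with a terminal alkyne triol, then Z-semihydrogenation.
- The C6′–C7′ bond and the (5′S,6′S)-diol come from a lithiated (S)-alkenyl oxirane and an (E)-alkenyl boronic ester (1,2-metallate shift, then oxidation).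
- The oxirane comes from an (E)-2-methyl enal (sulfonium ylide, hydrolytic kinetic resolution); the enal comes from cross-metathesis of a butenyl carbinol with methacrolein.
- The C2 carbinol stereocentre comes from lithiation–borylation of an (R)-butynyl carbamate with a butenyl boronic ester (1,2-metallate shift).

Assumption: the SMILES is read as (2S)-2-[(3E,5S,6S,7E)-5,6-dihydroxy-4,8,12-trimethyltrideca-3,7,11-trien-1-yl]-2,8-dimethyl-2H-chromen-6-ol; side-chain carbons carry primed locants below.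

**Route**

Step 1
Reactants: 1 (R)-4-(trimethylsilyl)but-3-yn-2-ol (C-silyl-protected (R)-but-3-yn-2-ol)
Product: 2 (R)-4-(trimethylsilyl)but-3-yn-2-yl N,N-diisopropylcarbamate
Conditions: iPr2NCOCl, Et3N, DMAP (cat.), toluene, 80 °C
Reagents that add atoms: N,N-diisopropylcarbamoyl chloride, ClC(=O)N(C(C)C)C(C)C
Why: Plain O-carbamoylation (acyl transfer) that leaves the (R) stereocentre untouched; the carbamate later directs α-lithiation and serves as the leaving group of the 1,2-shift.

Step 2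
Reactants: 2 (R)-4-(trimethylsilyl)but-3-yn-2-yl N,N-diisopropylcarbamate; 3 2-(but-3-en-1-yl)-4,4,5,5-tetramethyl-1,3,2-dioxaborolane (pinacol-protected but-3-enylboronic acid)
Product: 7 (3S)-3-methyl-1-(trimethylsilyl)hept-6-en-1-yn-3-ol, via lithiated carbamate 4 (not isolated), via boronate complex 5 (not isolated), via tertiary boronic ester 6 (not isolated)
Conditions: s-BuLi (1.2 equiv), TMEDA, Et2O, −78 °C; 3 (1.3 equiv), −78 °C → rt; then NaBO3·4H2O, THF/H2O, rt
Reagents that add atoms: sodium perborate, [Na+].[Na+].O[B-]1(O)OO[B-](O)(O)OO1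
Why: Lithiation–borylation (Hoppe-type α-lithiation, then stereospecific 1,2-metallate rearrangement): deprotonation gives 4 with retention, 3 is captured with retention to give 5, the butenyl group migrates from boron to carbon anti to the departing carbamate to give 6, and oxidation with retention sets the (S)-carbinol that becomes C2; the mild oxidant keeps the C–Si bond.

Step 3
Reactants: 7 (3S)-3-methyl-1-(trimethylsilyl)hept-6-en-1-yn-3-ol; 8 methacrolein (2-methylprop-2-enal)
Product: 9 (2E,6S)-6-hydroxy-2,6-dimethyl-8-(trimethylsilyl)oct-2-en-7-ynal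
Conditions: second-generation Hoveyda–Grubbs catalyst (5 mol %), 8 (10 equiv), CH2Cl2, 40 °C
Reagents that add atoms: none
Why: Olefin cross-metathesis of a terminal alkene with excess methacrolein gives the 2-methyl-2-enal with the thermodynamic (E) geometry; the silylated alkyne and the hindered carbinol do not engage the catalyst.

Step 4
Reactants: 9 (2E,6S)-6-hydroxy-2,6-dimethyl-8-(trimethylsilyl)oct-2-en-7-ynal
Product: 10 (3S,6E)-3-methyl-7-(oxiran-2-yl)-1-(trimethylsilyl)oct-6-en-1-yn-3-ol as a 1:1 mixture of oxirane epimers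
Conditions: Me3SI, n-BuLi, THF, −10 °C; then 9, −10 °C → rt
Reagents that add atoms: trimethylsulfonium iodide, C[S+](C)C.[I-]
Why: Corey–Chaykovsky epoxidation: the sulfonium methylide adds 1,2 to the enal and closes to the alkenyl oxirane; no facial control is expected, so both C5′ epimers form.

Step 5
Reactants: 10 (3S,6E)-3-methyl-7-(oxiran-2-yl)-1-(trimethylsilyl)oct-6-en-1-yn-3-ol (epimer mixture)
Product: 11 (3S,6E)-3-methyl-7-[(2S)-oxiran-2-yl]-1-(trimethylsilyl)oct-6-en-1-yn-3-ol
Conditions: (S,S)-[N,N′-bis(3,5-di-tert-butylsalicylidene)cyclohexane-1,2-diaminato]cobalt acetate (trivalent cobalt, 1 mol %), H2O (0.55 equiv), THF, 0 °C → rt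
Reagents that add atoms: none
Why: Jacobsen hydrolytic kinetic resolution of a terminal epoxide: the (S,S) catalyst hydrolyses the (R)-oxirane (sense as for propylene oxide and butadiene monoxide) and leaves the (S)-oxirane that carries the future C5′ stereocentre (at most 50 % yield).

Step 6
Reactants: 12 5-bromo-2-methylpent-2-ene
Product: 13 6-methylhept-5-en-1-yne
Conditions: LiC≡CH·H2NCH2CH2NH2, DMSO, 10 °C → rt
Reagents that add atoms: lithium acetylide ethylenediamine complex, [Li+].[C-]#C.NCCN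
Why: SN2 alkylation of lithium acetylide by a primary bromide.

Step 7
Reactants: 13 6-methylhept-5-en-1-yne
Product: 15 2-[(1E)-2,6-dimethylhepta-1,5-dien-1-yl]-4,4,5,5-tetramethyl-1,3,2-dioxaborolane, via alkenylalane 14 (not isolated)
Conditions: AlMe3 (2 equiv), Cp2ZrCl2 (20 mol %), CH2Cl2, 0 °C → rt; then iPrOBpin, −78 °C → rt
Reagents that add atoms: trimethylaluminium, C[Al](C)C; 2-isopropoxy-4,4,5,5-tetramethyl-1,3,2-dioxaborolane, CC(C)OB1OC(C)(C)C(C)(C)O1
Why: Negishi zirconium-catalysed syn-carboalumination puts methyl on the internal and aluminium on the terminal alkyne carbon (14, E geometry), and aluminium-to-boron exchange keeps the alkene geometry.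

Step 8
Reactants: 11 (3S,6E)-3-methyl-7-[(2S)-oxiran-2-yl]-1-(trimethylsilyl)oct-6-en-1-yn-3-ol; 15 2-[(1E)-2,6-dimethylhepta-1,5-dien-1-yl]-4,4,5,5-tetramethyl-1,3,2-dioxaborolane
Product: 19 (3S,6E,8S,9S,10E)-3,7,11,15-tetramethylhexadeca-6,10,14-trien-1-yne-3,8,9-triol, via lithiated oxirane 16 (not isolated), via boronate complex 17 (not isolated), via allylic boronic ester 18 (not isolated)
Conditions: 15 (2.0 equiv), lithium 2,2,6,6-tetramethylpiperidide (3.0 equiv, added to 11 + 15), THF, −78 → −30 °C, then 0 °C; then NaOH, H2O2, THF/MeOH, 0 °C → rt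
Reagents that add atoms: hydrogen peroxide, OO
Why: Proposed new method: the homologation of boronic esters with lithiated terminal epoxides (closest known reaction, shown for alkyl-substituted oxiranes with alkyl and aryl boronic esters) is extended to a 2-alkenyl oxirane and an alkenyl boronic ester; the hindered amide removes the oxirane CH2 proton trans to the alkenyl group to give 16, which 15 traps in situ with retention (17), the alkenyl group then shifts from boron to carbon anti to the breaking C–O bond with ring opening (18), and oxidation with retention gives the syn (5′S,6′S)-diol with the E alkene intact, while the alkaline methanol also cleaves the C–Si bond.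

Step 9
Reactants: 20 m-cresol (3-methylphenol)
Product: 21 4-iodo-3-methylphenol
Conditions: N-iodosuccinimide, TsOH·H2O (10 mol %), MeCN, 0 °C → rt
Reagents that add atoms: N-iodosuccinimide, O=C1CCC(=O)N1I
Why: Electrophilic aromatic iodination directed para by the hydroxyl group; the minor 6-iodo isomer is removed by chromatography.

Step 10
Reactants: 19 (3S,6E,8S,9S,10E)-3,7,11,15-tetramethylhexadeca-6,10,14-trien-1-yne-3,8,9-triol; 21 4-iodo-3-methylphenol
Product: 22 4-[(3S,6E,8S,9S,10E)-3,8,9-trihydroxy-3,7,11,15-tetramethylhexadeca-6,10,14-trien-1-yn-1-yl]-3-methylphenol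
Conditions: PdCl2(PPh3)2 (3 mol %), CuI (6 mol %), Et3N/THF, 40 °C
Reagents that add atoms: none
Why: Sonogashira coupling of a terminal alkyne with an aryl iodide; free hydroxyl groups are tolerated and no stereocentre is touched.

Step 11
Reactants: 22 4-[(3S,6E,8S,9S,10E)-3,8,9-trihydroxy-3,7,11,15-tetramethylhexadeca-6,10,14-trien-1-yn-1-yl]-3-methylphenol
Product: 23 4-[(1Z,3S,6E,8S,9S,10E)-3,8,9-trihydroxy-3,7,11,15-tetramethylhexadeca-1,6,10,14-tetraen-1-yl]-3-methylphenol
Conditions: H2 (1 atm), Pd on CaCO3 poisoned with Pb(OAc)2, quinoline, EtOAc, rt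
Reagents that add atoms: none
Why: Lindlar semihydrogenation (syn addition of H2) gives the (Z)-alkene that holds the tertiary hydroxyl next to the para carbon; the trisubstituted alkenes are not reduced.

Step 12
Reactants: 23 4-[(1Z,3S,6E,8S,9S,10E)-3,8,9-trihydroxy-3,7,11,15-tetramethylhexadeca-1,6,10,14-tetraen-1-yl]-3-methylphenol
Product: 25 (2S)-2-[(3E,5S,6S,7E)-5,6-dihydroxy-4,8,12-trimethyltrideca-3,7,11-trien-1-yl]-2,8-dimethyl-2H-chromen-6-ol, via spirodienone 24 (not isolated)
Conditions: PhI(OAc)2 (1.0 equiv, slow addition), MeCN, −30 °C; then BF3·OEt2 (20 mol %), CH2Cl2, −78 → −30 °C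
Reagents that add atoms: none
Why: Proposed new method: PhI(OAc)2 oxidises the phenol and the cis-held tertiary hydroxyl traps the para carbon to give the spiro-2,5-dihydrofuran dienone 24 (both spiro epimers; the carbinol C–O bond is never broken, so C2 stays S), then BF3 activation of the dienone triggers a cationic 1,2-shift of the ring alkenyl carbon from the spiro carbon to the unsubstituted ortho carbon (a vinyl group migrates well, the cation left behind is an oxocarbenium ion, and a shift to the methyl-bearing carbon is reversible and cannot aromatise) and loss of a proton aromatises, so the five-membered spiro ether expands to the 2H-chromene with the hydroxyl para to the ring oxygen and the methyl at C8; the closest known reaction is the dienone–phenol rearrangement of spiro ether and spiro lactone cyclohexadienones to 6-hydroxychromans and 6-hydroxydihydrocoumarins, where an sp3 carbon migrates.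

**Compound list**

1 | (R)-4-(trimethylsilyl)but-3-yn-2-ol | C[C@@H](O)C#C[Si](C)(C)C | starting material
2 | (R)-4-(trimethylsilyl)but-3-yn-2-yl N,N-diisopropylcarbamate | C[C@@H](OC(=O)N(C(C)C)C(C)C)C#C[Si](C)(C)C | intermediate
3 | 2-(but-3-en-1-yl)-4,4,5,5-tetramethyl-1,3,2-dioxaborolane | C=CCCB1OC(C)(C)C(C)(C)O1 | starting material
4 | α-lithiated carbamate of 2 (lithium in place of the carbinol hydrogen, configuration retained) | C[C@@]([Li])(OC(=O)N(C(C)C)C(C)C)C#C[Si](C)(C)C | intermediate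
5 | lithium boronate complex of 4 with 3 (boron in place of lithium, retention) | [Li+].C[C@@]([B-]1(CCC=C)OC(C)(C)C(C)(C)O1)(OC(=O)N(C(C)C)C(C)C)C#C[Si](C)(C)C | intermediate
6 | 2-[(3R)-3-methyl-1-(trimethylsilyl)hept-6-en-1-yn-3-yl]-4,4,5,5-tetramethyl-1,3,2-dioxaborolane | C[C@](B1OC(C)(C)C(C)(C)O1)(CCC=C)C#C[Si](C)(C)C | intermediate
7 | (3S)-3-methyl-1-(trimethylsilyl)hept-6-en-1-yn-3-ol | C=CCC[C@@](O)(C)C#C[Si](C)(C)C | intermediate
8 | methacrolein | CC(=C)C=O | starting material
9 | (2E,6S)-6-hydroxy-2,6-dimethyl-8-(trimethylsilyl)oct-2-en-7-ynal | O=C/C(C)=C/CC[C@@](O)(C)C#C[Si](C)(C)C | intermediate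
10 | (3S,6E)-3-methyl-7-(oxiran-2-yl)-1-(trimethylsilyl)oct-6-en-1-yn-3-ol, both oxirane epimers | C1OC1/C(C)=C/CC[C@@](O)(C)C#C[Si](C)(C)C | intermediate
11 | (3S,6E)-3-methyl-7-[(2S)-oxiran-2-yl]-1-(trimethylsilyl)oct-6-en-1-yn-3-ol | C1O[C@H]1/C(C)=C/CC[C@@](O)(C)C#C[Si](C)(C)C | intermediate
12 | 5-bromo-2-methylpent-2-ene | CC(C)=CCCBr | starting material
13 | 6-methylhept-5-en-1-yne | C#CCCC=C(C)C | intermediate
14 | [(1E)-2,6-dimethylhepta-1,5-dien-1-yl]dimethylalane | C[Al](C)/C=C(\C)CCC=C(C)C | intermediate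
15 | 2-[(1E)-2,6-dimethylhepta-1,5-dien-1-yl]-4,4,5,5-tetramethyl-1,3,2-dioxaborolane | CC(C)=CCC/C(C)=C/B1OC(C)(C)C(C)(C)O1 | intermediate
16 | lithiated oxirane from 11 (lithium on the oxirane CH2 carbon, trans to the alkenyl group; carbinol as lithium alkoxide) | [Li][C@@H]1O[C@H]1/C(C)=C/CC[C@@](O[Li])(C)C#C[Si](C)(C)C | intermediate
17 | lithium boronate complex of 16 with 15 | [Li+].CC(C)=CCC/C(C)=C/[B-]1(OC(C)(C)C(C)(C)O1)[C@@H]2O[C@H]2/C(C)=C/CC[C@@](O[Li])(C)C#C[Si](C)(C)C | intermediate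
18 | ring-opened allylic pinacol boronic ester (boron at C6′, lithium alkoxide at C5′ and at the carbinol) | CC(C)=CCC/C(C)=C/[C@H](B1OC(C)(C)C(C)(C)O1)[C@@H](O[Li])/C(C)=C/CC[C@@](O[Li])(C)C#C[Si](C)(C)C | intermediate
19 | (3S,6E,8S,9S,10E)-3,7,11,15-tetramethylhexadeca-6,10,14-trien-1-yne-3,8,9-triol | CC(C)=CCC/C(C)=C/[C@H](O)[C@@H](O)/C(C)=C/CC[C@@](O)(C)C#C | intermediate
20 | m-cresol | Cc1cccc(O)c1 | starting material
21 | 4-iodo-3-methylphenol | Cc1cc(O)ccc1I | intermediate
22 | 4-[(3S,6E,8S,9S,10E)-3,8,9-trihydroxy-3,7,11,15-tetramethylhexadeca-6,10,14-trien-1-yn-1-yl]-3-methylphenol | CC(C)=CCC/C(C)=C/[C@H](O)[C@@H](O)/C(C)=C/CC[C@@](O)(C)C#Cc1ccc(O)cc1C | intermediate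
23 | 4-[(1Z,3S,6E,8S,9S,10E)-3,8,9-trihydroxy-3,7,11,15-tetramethylhexadeca-1,6,10,14-tetraen-1-yl]-3-methylphenol | CC(C)=CCC/C(C)=C/[C@H](O)[C@@H](O)/C(C)=C/CC[C@@](O)(C)/C=C\c1ccc(O)cc1C | intermediate
24 | (2S)-2-[(3E,5S,6S,7E)-5,6-dihydroxy-4,8,12-trimethyltrideca-3,7,11-trien-1-yl]-2,6-dimethyl-1-oxaspiro[4.5]deca-3,6,9-trien-8-one, both spiro epimers | CC(C)=CCC/C(C)=C/[C@H](O)[C@@H](O)/C(C)=C/CC[C@@]1(C)C=CC2(O1)C=CC(=O)C=C2C | intermediate
25 | (2S)-2-[(3E,5S,6S,7E)-5,6-dihydroxy-4,8,12-trimethyltrideca-3,7,11-trien-1-yl]-2,8-dimethyl-2H-chromen-6-ol | CC(C)=CCC/C(C)=C/[C@H](O)[C@@H](O)/C(C)=C/CC[C@@]1(C)C=Cc2cc(O)cc(C)c2O1 | target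

**Step count and risks**

Total: 12 steps. Longest linear sequence: 9 steps (1, 2, 3, 4, 5, 8, 10, 11, 12).

The three steps most likely to fail:

Step 12 (proposed new step). Risks: over-oxidation of the electron-rich product if oxidant remains, slow glycol cleavage by the iodine reagent, acid-induced ionisation of the allylic diol, and the alkenyl group shifting first to the methyl-bearing carbon. Fallback by known chemistry, setting out from 22 and coming back at 25: hydrogenation of 22 with RhCl(PPh3)3 and H2 reduces only the alkyne, giving the saturated phenol 4-[(3S,6E,8S,9S,10E)-3,8,9-trihydroxy-3,7,11,15-tetramethylhexadeca-6,10,14-trien-1-yl]-3-methylphenol F1. PhI(OAc)2 then gives the saturated spiro ether (2S)-2-[(3E,5S,6S,7E)-5,6-dihydroxy-4,8,12-trimethyltrideca-3,7,11-trien-1-yl]-2,6-dimethyl-1-oxaspiro[4.5]deca-6,9-dien-8-one F2. The established acid-mediated dienone–phenol rearrangement (sp3 carbon shift, BF3·OEt2) gives the chromanol (2S)-2-[(3E,5S,6S,7E)-5,6-dihydroxy-4,8,12-trimethyltrideca-3,7,11-trien-1-yl]-2,8-dimethyl-3,4-dihydro-2H-chromen-6-ol F3. DDQ dehydrogenation in benzene, as used to turn 6-hydroxychromans of the tocopherol family into chromenols, gives 25.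

Step 8 (proposed new step). Risks: the amide base may deprotonate the allylic oxirane C–H or cause 1,4-elimination to a dienol, and the β-oxido boronic ester 18 may eliminate to a conjugated triene before oxidation. Fallback by known chemistry, setting out from 10 (with 13 for the alkenyl partner) and coming back at 19: hydrolytic kinetic resolution of 10 with the (R,R) enantiomer of the cobalt salen catalyst converts the (S)-oxirane into the diol (2S,3E,7S)-3,7-dimethyl-9-(trimethylsilyl)non-3-en-8-yne-1,2,7-triol F4. TESCl and imidazole give (3S,6E,8S)-3,7-dimethyl-8,9-bis(triethylsilyloxy)-1-(trimethylsilyl)non-6-en-1-yn-3-ol F5. Swern oxidation, which oxidises the primary silyl ether directly, gives the aldehyde (2S,3E,7S)-7-hydroxy-3,7-dimethyl-2-(triethylsilyloxy)-9-(trimethylsilyl)non-3-en-8-ynal F6. Carboalumination of 13 (AlMe3, Cp2ZrCl2) and quenching with I2 gives (1E)-1-iodo-2,6-dimethylhepta-1,5-diene F7, which t-BuLi and ZnBr2 convert into bromo[(1E)-2,6-dimethylhepta-1,5-dien-1-yl]zinc F8. Chelation-controlled addition of F8 to F6 in the presence of EtZnCl gives the syn adduct (3S,6E,8S,9S,10E)-3,7,11,15-tetramethyl-8-(triethylsilyloxy)-1-(trimethylsilyl)hexadeca-6,10,14-trien-1-yne-3,9-diol F9, and TBAF removes both silyl groups to give 19.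

Step 2. Risks: the lithiated propargylic carbamate may lose configuration or react at the allenyl terminus, and the 1,2-shift may be slow. Fallback by known chemistry, setting out from 1 (racemic 1 then suffices) and coming back at 7: MnO2 oxidation gives 4-(trimethylsilyl)but-3-yn-2-one F10. Addition of but-3-enylmagnesium bromide with CeCl3 at −78 °C gives racemic 3-methyl-1-(trimethylsilyl)hept-6-en-1-yn-3-ol F11. Preparative chromatography on a chiral stationary phase delivers the (S)-enantiomer 7.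

**Further compounds**

F1 | step 12 | 4-[(3S,6E,8S,9S,10E)-3,8,9-trihydroxy-3,7,11,15-tetramethylhexadeca-6,10,14-trien-1-yl]-3-methylphenol | CC(C)=CCC/C(C)=C/[C@H](O)[C@@H](O)/C(C)=C/CC[C@@](O)(C)CCc1ccc(O)cc1C
F2 | step 12 | (2S)-2-[(3E,5S,6S,7E)-5,6-dihydroxy-4,8,12-trimethyltrideca-3,7,11-trien-1-yl]-2,6-dimethyl-1-oxaspiro[4.5]deca-6,9-dien-8-one | CC(C)=CCC/C(C)=C/[C@H](O)[C@@H](O)/C(C)=C/CC[C@@]1(C)CCC2(O1)C=CC(=O)C=C2C
F3 | step 12 | (2S)-2-[(3E,5S,6S,7E)-5,6-dihydroxy-4,8,12-trimethyltrideca-3,7,11-trien-1-yl]-2,8-dimethyl-3,4-dihydro-2H-chromen-6-ol | CC(C)=CCC/C(C)=C/[C@H](O)[C@@H](O)/C(C)=C/CC[C@@]1(C)CCc2cc(O)cc(C)c2O1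
F4 | step 8 | (2S,3E,7S)-3,7-dimethyl-9-(trimethylsilyl)non-3-en-8-yne-1,2,7-triol | OC[C@@H](O)/C(C)=C/CC[C@@](O)(C)C#C[Si](C)(C)C
F5 | step 8 | (3S,6E,8S)-3,7-dimethyl-8,9-bis(triethylsilyloxy)-1-(trimethylsilyl)non-6-en-1-yn-3-ol | CC[Si](CC)(CC)OC[C@@H](O[Si](CC)(CC)CC)/C(C)=C/CC[C@@](O)(C)C#C[Si](C)(C)C
F6 | step 8 | (2S,3E,7S)-7-hydroxy-3,7-dimethyl-2-(triethylsilyloxy)-9-(trimethylsilyl)non-3-en-8-ynal | O=C[C@@H](O[Si](CC)(CC)CC)/C(C)=C/CC[C@@](O)(C)C#C[Si](C)(C)C
F7 | step 8 | (1E)-1-iodo-2,6-dimethylhepta-1,5-diene | CC(C)=CCC/C(C)=C/I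
F8 | step 8 | bromo[(1E)-2,6-dimethylhepta-1,5-dien-1-yl]zinc | CC(C)=CCC/C(C)=C/[Zn]Br
F9 | step 8 | (3S,6E,8S,9S,10E)-3,7,11,15-tetramethyl-8-(triethylsilyloxy)-1-(trimethylsilyl)hexadeca-6,10,14-trien-1-yne-3,9-diol | CC(C)=CCC/C(C)=C/[C@H](O)[C@@H](O[Si](CC)(CC)CC)/C(C)=C/CC[C@@](O)(C)C#C[Si](C)(C)C
F10 | step 2 | 4-(trimethylsilyl)but-3-yn-2-one | CC(=O)C#C[Si](C)(C)C
F11 | step 2 | racemic 3-methyl-1-(trimethylsilyl)hept-6-en-1-yn-3-ol | C=CCCC(C)(O)C#C[Si](C)(C)C
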